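The violet run was charged with more starting complex than the ochre run, 0.11 M against 0.073 M, yet its reading at 25.0 h comes to 8.80 mM of complex with one exchanged against 8.03 mM in the ochre run. With a scatter of 1.5 percentage points on each reading, we treat these two amounts as one.

the same everywhere: gas 31 mM (held)
- ochre: starting complex 0.073 M; run made earlier
- violet: starting complex 0.11 M; run made earlier
- flask: starting complex 0.052 M; time 25 h

| run | time / h | starting complex / % | complex with one exchanged / % |
|---|---|---|---|
| ochre | 1.50 | 99 | 5 |
| ochre | 5.00 | 99 | 2 |
| ochre | 8.00 | 98 | 3 |
| ochre | 12.0 | 96 | 5 |
| ochre | 20.0 | 89 | 10 |
| ochre | 25.0 | 94 | 11 |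
| ochre | 30.0 | 86 | 12 |
| violet | 1.50 | 99 | 0 |
| violet | 5.00 | 100 | 1 |
| violet | 8.00 | 99 | 2 |
| violet | 12.0 | 96 | 2 |
| violet | 20.0 | 95 | 6 |
| violet | 25.0 | 91 | 8 |
| violet | 30.0 | 90 | 9 |

(scatter of a reading: 1.5 percentage points)

- leaving ligand is meant together with its idle adduct
- at the start none of incoming ligand is dissolved
- what was read earlier has a scatter of 1.5 percentage points, one standard deviation
- reactions considered so far: starting complex + incoming ligand -> leaving ligand + complex with one exchanged; complex with two exchanged + incoming ligand -> leaving ligand + complex with three exchanged; complex with three exchanged + incoming ligand -> leaving ligand + complex with four exchanged; complex with one exchanged + incoming ligand -> leaving ligand + complex with two exchanged; leaving ligand + incoming ligand <-> idle adduct; gas <-> incoming ligand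
- the earlier runs do not show how much of incoming ligand is bound; that part of a forecast is a guess

* part of the starting complex that has reacted at 25 h
* share of the unused incoming ligand that is free and not bound as idle adduct, at 25 h

So we keep a ledger of the incoming ligand. The opening balance is empty: none is dissolved at the start, so every mole has to cross from the gas. The first entry is exchange, where each step spends one mole of incoming ligand and frees one mole of leaving ligand. The mean of the two readings, scatter included, gives the bill B, the ligand spent on first exchanges by that time, 8.41 mM. The second entry is ligand bound to leaving ligand as idle adduct, and the third is ligand left free, but the readings show neither. Since the two readings moved so little with the charge, we carry B unchanged to the new flask, and our reckoning gives 16.2% reacted there.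

The forecast differs from our reckoning: it gave 13% reacted and 65% free, reasoning that “moderate binding leaves most ligand free”.

The flask gives 13.9% reacted and 30.3% free, with 0.00596 M of ligand bound as idle adduct and 0.00259 M free at 25.0 h.

    starting complex + incoming ligand → leaving ligand + complex with one exchanged (k = 2.80 M⁻¹ h⁻¹)
    complex with two exchanged + incoming ligand → leaving ligand + complex with three exchanged (k = 4.20 M⁻¹ h⁻¹)
    complex with three exchanged + incoming ligand → leaving ligand + complex with four exchanged (k = 0.290 M⁻¹ h⁻¹)
    complex with one exchanged + incoming ligand → leaving ligand + complex with two exchanged (k = 0.450 M⁻¹ h⁻¹)
    leaving ligand + incoming ligand ⇌ idle adduct, settled at all times (K = 1700 M⁻¹)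
    gas ⇌ incoming ligand, rate k6*(csat - [incoming ligand]) (kL = 0.0220 h⁻¹)

The flask's bill of first exchanges comes to 7.22 mM, somewhat less than our B. So little of its charge has reacted because of the slow crossing from gas to incoming ligand acting together with the time given. Without that slowness the flask reaches 87.8%, and left ten times as long it reaches 94.5%.

For a neighbour flask with 0.088 M of starting complex, B gives 9.56% reacted. The computed result for that neighbour flask is 9.52%.

(The data were computed for substances that don't exist.)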